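**Plan**
- Retrosynthesis: the two MOM ethers and the silyl ether are unmasked last. Ring B of the naphthazarin is cut at C1–C8a and C4–C4a (aryne plus furan, the furan oxygen becoming one quinone oxygen), then the ester C–O bond and the side-chain C1'–C2' bond (alkynyl addition to furan-3-carbaldehyde).
- Enabling feature: ring B (C1 to C4, side chain on C2) is fused to a ring A whose only substituents are the oxygens on C5 and C8, so ring A corresponds to a benzyne with a mirror plane. Either orientation of a 3-substituted furan, and either naphthol formed on opening, leads to the same 2-substituted quinone.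
- Forward order: the side chain is built on the furan (alkynylation, trans-reduction, acylation). Ring A comes ready-made from hydroquinone as an ortho-silylaryl triflate. Ring B closes in the aryne–furan [4+2], then oxabicycle → naphthol → p-quinone, and one acid step frees the three hydroxyls.
- Stereochemistry: C1' (R) comes from a BINOL/Ti(OiPr)4-controlled alkynylzinc addition, the acyl C2 (R) from (R)-2-methylbutanoic acid, and the E-alkene from trans-hydroalumination. The bridgehead centres of the cycloadduct are transient.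

Key step: step 10

Assumption: furan-3-carbaldehyde is taken to follow the facial preference of benzaldehyde-type substrates in BINOL/Ti(OiPr)4 alkynylzinc additions, (R)-BINOL giving Re-face attack; if the sense proved opposite, (S)-BINOL would be used in step 2 with no other change.

**Route**

Step 1
Reactants: 1 2-methylbut-3-yn-2-ol
Product: 2 triethyl[(2-methylbut-3-yn-2-yl)oxy]silane
Conditions: TESCl, imidazole, DMAP (cat.), DMF, rt
Reagents that add atoms: chlorotriethylsilane, CC[Si](Cl)(CC)CC
Why: Standard imidazole/DMAP-assisted silyl ether formation; the unhindered tertiary propargylic hydroxyl is silylated and the acetylenic C–H stays free for metalation.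

Step 2
Reactants: 2 triethyl[(2-methylbut-3-yn-2-yl)oxy]silane; 3 furan-3-carbaldehyde
Product: 5 (1R)-1-(furan-3-yl)-4-methyl-4-(triethylsilyloxy)pent-2-yn-1-ol, via alkynyl(ethyl)zinc 4 (not isolated)
Conditions: 2 (2.2 equiv), Et2Zn (2.2 equiv), toluene, reflux; then (R)-BINOL (20 mol%), Ti(OiPr)4 (50 mol%), Et2O, rt; then 3, rt; aqueous work-up
Reagents that add atoms: none
Why: BINOL–titanium-catalysed enantioselective addition of an alkynylzinc to an aldehyde, which is at its best with aromatic and heteroaromatic aldehydes; the (R)-BINOL complex should direct the alkynyl group to the Re face of 3, which sets C1 as R (furan-3-yl outranks the alkynyl group).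

Step 3
Reactants: 5 (1R)-1-(furan-3-yl)-4-methyl-4-(triethylsilyloxy)pent-2-yn-1-ol
Product: 6 (1R,2E)-1-(furan-3-yl)-4-methyl-4-(triethylsilyloxy)pent-2-en-1-ol
Conditions: NaAlH2(OCH2CH2OMe)2 (Red-Al), THF, 0 °C → rt; aq. Rochelle salt
Reagents that add atoms: none
Why: Alkoxide-directed trans-hydroalumination of a propargylic alcohol followed by protonolysis gives only the E-allylic alcohol; the carbinol centre is not involved and the tertiary silyloxy group is too poor a leaving group at 0 °C for allene formation.

Step 4
Reactants: 6 (1R,2E)-1-(furan-3-yl)-4-methyl-4-(triethylsilyloxy)pent-2-en-1-ol; 7 (2R)-2-methylbutanoic acid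
Product: 8 (1R,2E)-1-(furan-3-yl)-4-methyl-4-(triethylsilyloxy)pent-2-en-1-yl (2R)-2-methylbutanoate
Conditions: DCC, DMAP (10 mol%), CH2Cl2, 0 °C → rt
Reagents that add atoms: none
Why: Steglich esterification acylates the secondary alcohol at oxygen, so C1 keeps its R configuration, and with catalytic DMAP at 0 °C the α-stereocentre of the acid should not enolise.

Step 5
Reactants: 9 hydroquinone
Product: 10 1,4-bis(methoxymethoxy)benzene
Conditions: NaH, MOMCl, DMF, 0 °C → rt
Reagents that add atoms: chloromethyl methyl ether, COCCl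
Why: Williamson-type O-alkylation of the bis-phenoxide with MOMCl installs two acetal ethers that tolerate organolithiums and fluoride and serve as ortho-directing groups.

Step 6
Reactants: 10 1,4-bis(methoxymethoxy)benzene
Product: 13 2,5-bis(methoxymethoxy)phenol, via aryllithium 11 (not isolated), via dimethyl arylboronate 12 (not isolated)
Conditions: n-BuLi, THF, 0 °C; B(OMe)3, −78 °C → rt; then 30% H2O2, aq. NaOH, 0 °C → rt
Reagents that add atoms: hydrogen peroxide, OO (trimethyl borate, COB(OC)OC, supplies only the boronate atoms of intermediate 12, which are lost again)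
Why: Directed ortho-metalation next to a MOM ether, borylation and alkaline peroxide oxidation of the C–B bond is the standard hydroxylation of an arene C–H; the four ring hydrogens of 10 are equivalent, so only one phenol can form.

Step 7
Reactants: 13 2,5-bis(methoxymethoxy)phenol
Product: 14 2,5-bis(methoxymethoxy)phenyl N-(propan-2-yl)carbamate
Conditions: i-PrNCO, Et3N (cat.), CH2Cl2, rt
Reagents that add atoms: isopropyl isocyanate, CC(C)N=C=O
Why: Base-catalysed addition of the phenol to the isocyanate gives the secondary carbamate, which directs the next lithiation and can later be removed under mild conditions.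

Step 8
Reactants: 14 2,5-bis(methoxymethoxy)phenyl N-(propan-2-yl)carbamate
Product: 18 3,6-bis(methoxymethoxy)-2-(trimethylsilyl)phenyl N-(propan-2-yl)carbamate, via N-TBS carbamate 15 (not isolated), via ortho-lithiated N-TBS carbamate 16 (not isolated), via N-TBS C-TMS carbamate 17 (not isolated)
Conditions: TBSOTf, TMEDA, Et2O, 0 °C → rt; n-BuLi, TMEDA, −78 °C; TMSCl, −78 °C → rt; brief aq. NaHSO4 work-up
Reagents that add atoms: chlorotrimethylsilane, C[Si](C)(C)Cl (tert-butyldimethylsilyl triflate, CC(C)(C)[Si](C)(C)OS(=O)(=O)C(F)(F)F, supplies only the transient N-silyl group of 15 to 17)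
Why: Directed ortho-metalation of the carbamate silylated on nitrogen in the flask; the only C–H flanked by two directing groups (carbamate and MOM ether) is lithiated, N-silylation prevents N–H deprotonation, and at −78 °C the aryllithium is trapped by TMSCl before an anionic Fries shift can occur.

Step 9
Reactants: 18 3,6-bis(methoxymethoxy)-2-(trimethylsilyl)phenyl N-(propan-2-yl)carbamate
Product: 20 3,6-bis(methoxymethoxy)-2-(trimethylsilyl)phenyl trifluoromethanesulfonate, via silylphenol 19 (not isolated)
Conditions: DBU, Et2NH, MeCN, 40 °C; then PhNTf2, rt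
Reagents that add atoms: N-phenylbis(trifluoromethanesulfonimide), O=S(=O)(N(c1ccccc1)S(=O)(=O)C(F)(F)F)C(F)(F)F
Why: DBU induces E1cB loss of isopropyl isocyanate (captured by Et2NH as the urea) from the secondary carbamate and the released phenoxide is triflated in the same flask by PhNTf2, the usual one-pot route from ortho-silylaryl carbamates to aryne precursors.

Step 10
Reactants: 8 (1R,2E)-1-(furan-3-yl)-4-methyl-4-(triethylsilyloxy)pent-2-en-1-yl (2R)-2-methylbutanoate; 20 3,6-bis(methoxymethoxy)-2-(trimethylsilyl)phenyl trifluoromethanesulfonate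
Product: 22 (1R,2E)-1-[5,8-bis(methoxymethoxy)-1,4-dihydro-1,4-epoxynaphthalen-2-yl]-4-methyl-4-(triethylsilyloxy)pent-2-en-1-yl (2R)-2-methylbutanoate (both bridgehead diastereomers), via 3,6-bis(methoxymethoxy)benzyne 21 (not isolated)
Conditions: 20 (1.5 equiv), CsF (3 equiv), MeCN, rt
Reagents that add atoms: none
Why: Fluoride attacks the trimethylsilyl group of 20 and the aryl anion expels triflate to give benzyne 21, whose strained triple bond is trapped by the furan diene of 8 in a concerted suprafacial [4+2] cycloaddition (aryne–furan Diels–Alder reaction, the standard use of ortho-silylaryl triflates). Ring B closes by this single cycloaddition: furan C2 and C5 bond to the two aryne carbons, forming C1–C8a and C4–C4a at once and leaving the furan oxygen as the 1,4-bridge. The two bridgehead stereocentres are tied to each other by the bicycle, but their sense relative to C1' is not controlled because the side-chain centre is too remote from the diene faces; this is harmless, as both are erased in step 11. The step needs the aryne to choose the furan over the side-chain alkene, which is secured because furan is among the fastest aryne traps and the E-disubstituted alkene is a poor ene or [2+2] partner. CsF in MeCN at room temperature is neutral enough to leave the ester, the tertiary silyl ether, the MOM acetals and the C1' configuration alone. No regiochemical question arises, since 21 has a mirror plane through the triple bond and either orientation of the furan gives the same constitution.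

Step 11
Reactants: 22 (1R,2E)-1-[5,8-bis(methoxymethoxy)-1,4-dihydro-1,4-epoxynaphthalen-2-yl]-4-methyl-4-(triethylsilyloxy)pent-2-en-1-yl (2R)-2-methylbutanoate
Product: 25 (1R,2E)-1-[5,8-bis(methoxymethoxy)-1,4-dioxo-1,4-dihydronaphthalen-2-yl]-4-methyl-4-(triethylsilyloxy)pent-2-en-1-yl (2R)-2-methylbutanoate, via 1-hydroxy naphthol regioisomer 23 (not isolated), via 4-hydroxy naphthol regioisomer 24 (not isolated)
Conditions: Cu(OTf)2 (5 mol%), CH2Cl2, 0 °C; filtration through basic alumina, evaporation; then PhI(OAc)2 (2.2 equiv), MeCN/H2O (3:1), 0 °C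
Reagents that add atoms: water, O
Why: Cu(OTf)2 ionises a bridging C–O bond (helped by the ortho MOM-oxy group) to a benzylic-allylic cation that undergoes 1,2-hydride shift and enolisation to naphthols 23 and 24 (Lewis-acid isomerisation of 7-oxabenzonorbornadienes), and PhI(OAc)2 in wet MeCN then oxidises either free naphthol at its para position to the same p-quinone (hypervalent-iodine phenol oxidation), leaving the etherified ring A, the ester and both stereocentres untouched.

Step 12
Reactants: 25 (1R,2E)-1-[5,8-bis(methoxymethoxy)-1,4-dioxo-1,4-dihydronaphthalen-2-yl]-4-methyl-4-(triethylsilyloxy)pent-2-en-1-yl (2R)-2-methylbutanoate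
Product: 26 (1R,2E)-1-(5,8-dihydroxy-1,4-dioxo-1,4-dihydronaphthalen-2-yl)-4-hydroxy-4-methylpent-2-en-1-yl (2R)-2-methylbutanoate
Conditions: 2 M aq. HCl/THF (1:4), 0 °C → rt
Reagents that add atoms: none
Why: Acid hydrolysis of the two MOM acetals, made labile because each aryloxy leaving group is a vinylogous carboxylate that ends hydrogen-bonded to a quinone carbonyl, and of the tertiary silyl ether, in an alcohol-free medium too mild to ionise the tertiary allylic alcohol or the quinone-deactivated C1' ester.

**Compound list**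
1 | 2-methylbut-3-yn-2-ol | CC(C)(O)C#C | starting material
2 | triethyl[(2-methylbut-3-yn-2-yl)oxy]silane | CC[Si](CC)(CC)OC(C)(C)C#C | intermediate
3 | furan-3-carbaldehyde | O=Cc1ccoc1 | starting material
4 | ethyl[3-methyl-3-(triethylsilyloxy)but-1-yn-1-yl]zinc | CC[Zn]C#CC(C)(C)O[Si](CC)(CC)CC | intermediate
5 | (1R)-1-(furan-3-yl)-4-methyl-4-(triethylsilyloxy)pent-2-yn-1-ol | O[C@H](C#CC(C)(C)O[Si](CC)(CC)CC)c1ccoc1 | intermediate
6 | (1R,2E)-1-(furan-3-yl)-4-methyl-4-(triethylsilyloxy)pent-2-en-1-ol | O[C@H](/C=C/C(C)(C)O[Si](CC)(CC)CC)c1ccoc1 | intermediate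
7 | (2R)-2-methylbutanoic acid | CC[C@@H](C)C(=O)O | starting material
8 | (1R,2E)-1-(furan-3-yl)-4-methyl-4-(triethylsilyloxy)pent-2-en-1-yl (2R)-2-methylbutanoate | CC[C@@H](C)C(=O)O[C@H](/C=C/C(C)(C)O[Si](CC)(CC)CC)c1ccoc1 | intermediate
9 | hydroquinone (benzene-1,4-diol) | Oc1ccc(O)cc1 | starting material
10 | 1,4-bis(methoxymethoxy)benzene | COCOc1ccc(OCOC)cc1 | intermediate
11 | [2,5-bis(methoxymethoxy)phenyl]lithium | [Li]c1cc(OCOC)ccc1OCOC | intermediate
12 | dimethyl [2,5-bis(methoxymethoxy)phenyl]boronate | COB(OC)c1cc(OCOC)ccc1OCOC | intermediate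
13 | 2,5-bis(methoxymethoxy)phenol | Oc1cc(OCOC)ccc1OCOC | intermediate
14 | 2,5-bis(methoxymethoxy)phenyl N-(propan-2-yl)carbamate | CC(C)NC(=O)Oc1cc(OCOC)ccc1OCOC | intermediate
15 | 2,5-bis(methoxymethoxy)phenyl N-(tert-butyldimethylsilyl)-N-(propan-2-yl)carbamate | CC(C)N(C(=O)Oc1cc(OCOC)ccc1OCOC)[Si](C)(C)C(C)(C)C | intermediate
16 | 2-lithio-3,6-bis(methoxymethoxy)phenyl N-(tert-butyldimethylsilyl)-N-(propan-2-yl)carbamate | CC(C)N(C(=O)Oc1c([Li])c(OCOC)ccc1OCOC)[Si](C)(C)C(C)(C)C | intermediate
17 | 3,6-bis(methoxymethoxy)-2-(trimethylsilyl)phenyl N-(tert-butyldimethylsilyl)-N-(propan-2-yl)carbamate | CC(C)N(C(=O)Oc1c([Si](C)(C)C)c(OCOC)ccc1OCOC)[Si](C)(C)C(C)(C)C | intermediate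
18 | 3,6-bis(methoxymethoxy)-2-(trimethylsilyl)phenyl N-(propan-2-yl)carbamate | CC(C)NC(=O)Oc1c([Si](C)(C)C)c(OCOC)ccc1OCOC | intermediate
19 | 3,6-bis(methoxymethoxy)-2-(trimethylsilyl)phenol | Oc1c([Si](C)(C)C)c(OCOC)ccc1OCOC | intermediate
20 | 3,6-bis(methoxymethoxy)-2-(trimethylsilyl)phenyl trifluoromethanesulfonate | COCOc1ccc(OCOC)c([Si](C)(C)C)c1OS(=O)(=O)C(F)(F)F | intermediate
21 | 3,6-bis(methoxymethoxy)benzyne | COCOC1=CC=C(OCOC)C#C1 | intermediate
22 | (1R,2E)-1-[5,8-bis(methoxymethoxy)-1,4-dihydro-1,4-epoxynaphthalen-2-yl]-4-methyl-4-(triethylsilyloxy)pent-2-en-1-yl (2R)-2-methylbutanoate, mixture of the two bridgehead diastereomers (bridgeheads left unassigned) | CC[C@@H](C)C(=O)O[C@H](/C=C/C(C)(C)O[Si](CC)(CC)CC)C1=CC2OC1c1c(OCOC)ccc(OCOC)c12 | intermediate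
23 | (1R,2E)-1-[1-hydroxy-5,8-bis(methoxymethoxy)naphthalen-2-yl]-4-methyl-4-(triethylsilyloxy)pent-2-en-1-yl (2R)-2-methylbutanoate | CC[C@@H](C)C(=O)O[C@H](/C=C/C(C)(C)O[Si](CC)(CC)CC)c1ccc2c(OCOC)ccc(OCOC)c2c1O | intermediate
24 | (1R,2E)-1-[4-hydroxy-5,8-bis(methoxymethoxy)naphthalen-2-yl]-4-methyl-4-(triethylsilyloxy)pent-2-en-1-yl (2R)-2-methylbutanoate | CC[C@@H](C)C(=O)O[C@H](/C=C/C(C)(C)O[Si](CC)(CC)CC)c1cc(O)c2c(OCOC)ccc(OCOC)c2c1 | intermediate
25 | (1R,2E)-1-[5,8-bis(methoxymethoxy)-1,4-dioxo-1,4-dihydronaphthalen-2-yl]-4-methyl-4-(triethylsilyloxy)pent-2-en-1-yl (2R)-2-methylbutanoate | CC[C@@H](C)C(=O)O[C@H](/C=C/C(C)(C)O[Si](CC)(CC)CC)C1=CC(=O)c2c(OCOC)ccc(OCOC)c2C1=O | intermediate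
26 | (1R,2E)-1-(5,8-dihydroxy-1,4-dioxo-1,4-dihydronaphthalen-2-yl)-4-hydroxy-4-methylpent-2-en-1-yl (2R)-2-methylbutanoate | CC[C@@H](C)C(=O)O[C@H](/C=C/C(C)(C)O)C1=CC(=O)c2c(O)ccc(O)c2C1=O | target

**Step count**
Total: 12 steps (4 to furan ester 8, 5 to aryne precursor 20, 3 after their union).
Longest linear sequence: 8 steps (steps 5 to 12, from hydroquinone 9).

**Steps most likely to fail and fallbacks**

Step 11. Under the Lewis acid, the cation formed next to C2 may be captured by the neighbouring acyloxy group (acyloxonium formation, then acyl transfer to the new naphthol oxygen or erosion at C1'). The allylic C–O bonds of the side chain may also ionise, and the minor naphthol 24 may be oxidised partly at its free ortho position. The fallback moves the acylation to the end so that no participating ester is present during opening and oxidation. It sets out from alcohol 6, which is silylated (TESCl, imidazole, DMF) to (1R,2E)-1-(furan-3-yl)-4-methylpent-2-ene-1,4-diol bis(triethylsilyl) ether F1. Cycloaddition of F1 with 20 under CsF in MeCN should give the corresponding 5,8-bis(methoxymethoxy)-1,4-epoxy-1,4-dihydronaphthalene F2. Acid-catalysed opening and PhI(OAc)2 oxidation as in step 11 should give the bis-silyl bis-MOM quinone F3. Aqueous HCl in THF then removes all four protecting groups to give 5,8-dihydroxy-2-[(1R,2E)-1,4-dihydroxy-4-methylpent-2-en-1-yl]naphthalene-1,4-dione F4. Carbodiimide acylation of F4 with acid 7 (DCC, catalytic DMAP, CH2Cl2, 0 °C) should select the secondary C1' hydroxyl, because the tertiary alcohol and the chelated peri-hydroxyls are unreactive, and the route is rejoined at 26.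

Step 12. Cleavage of the MOM acetals may be too slow under acid mild enough for the side chain. Under stronger acid the tertiary allylic alcohol may ionise, leading to allylic transposition or elimination. The fallback sets out from 25 and splits the deprotection into two non-Brønsted stages. MgBr2·OEt2 in Et2O/CH2Cl2 should remove the two peri MOM groups by bromide attack on the magnesium-chelated acetals, giving (1R,2E)-1-(5,8-dihydroxy-1,4-dioxo-1,4-dihydronaphthalen-2-yl)-4-methyl-4-(triethylsilyloxy)pent-2-en-1-yl (2R)-2-methylbutanoate F5. Pyridine-buffered HF·pyridine in THF then cleaves the tertiary silyl ether without generating a cation, and the route is rejoined at 26.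

Step 2. Facial selectivity may be poor with the small heteroaromatic aldehyde and the hindered alkyne, or the alkynylzinc addition may be sluggish. The fallback sets out from 2 and 3 and sets the carbinol centre by reagent-controlled ketone reduction instead. The lithium acetylide of 2 (n-BuLi, THF, −78 °C) adds to 3 to give racemic 1-(furan-3-yl)-4-methyl-4-(triethylsilyloxy)pent-2-yn-1-ol F6. MnO2 in CH2Cl2 oxidises F6 to 1-(furan-3-yl)-4-methyl-4-(triethylsilyloxy)pent-2-yn-1-one F7. Midland reduction of F7 with (S)-Alpine-borane (from (−)-α-pinene), in which the alkynyl group acts as the small substituent, should give the R alcohol, and the route is rejoined at 5.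

**Further compounds**
F1 | step 11 | (1R,2E)-1-(furan-3-yl)-4-methylpent-2-ene-1,4-diol bis(triethylsilyl) ether | CC[Si](CC)(CC)O[C@H](/C=C/C(C)(C)O[Si](CC)(CC)CC)c1ccoc1
F2 | step 11 | 5,8-bis(methoxymethoxy)-2-[(1R,2E)-4-methyl-1,4-bis(triethylsilyloxy)pent-2-en-1-yl]-1,4-dihydro-1,4-epoxynaphthalene (both bridgehead diastereomers) | CC[Si](CC)(CC)O[C@H](/C=C/C(C)(C)O[Si](CC)(CC)CC)C1=CC2OC1c1c(OCOC)ccc(OCOC)c12
F3 | step 11 | 5,8-bis(methoxymethoxy)-2-[(1R,2E)-4-methyl-1,4-bis(triethylsilyloxy)pent-2-en-1-yl]naphthalene-1,4-dione | CC[Si](CC)(CC)O[C@H](/C=C/C(C)(C)O[Si](CC)(CC)CC)C1=CC(=O)c2c(OCOC)ccc(OCOC)c2C1=O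
F4 | step 11 | 5,8-dihydroxy-2-[(1R,2E)-1,4-dihydroxy-4-methylpent-2-en-1-yl]naphthalene-1,4-dione | O[C@H](/C=C/C(C)(C)O)C1=CC(=O)c2c(O)ccc(O)c2C1=O
F5 | step 12 | (1R,2E)-1-(5,8-dihydroxy-1,4-dioxo-1,4-dihydronaphthalen-2-yl)-4-methyl-4-(triethylsilyloxy)pent-2-en-1-yl (2R)-2-methylbutanoate | CC[C@@H](C)C(=O)O[C@H](/C=C/C(C)(C)O[Si](CC)(CC)CC)C1=CC(=O)c2c(O)ccc(O)c2C1=O
F6 | step 2 | racemic 1-(furan-3-yl)-4-methyl-4-(triethylsilyloxy)pent-2-yn-1-ol | OC(C#CC(C)(C)O[Si](CC)(CC)CC)c1ccoc1
F7 | step 2 | 1-(furan-3-yl)-4-methyl-4-(triethylsilyloxy)pent-2-yn-1-one | O=C(C#CC(C)(C)O[Si](CC)(CC)CC)c1ccoc1
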